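The south-east run, cooler and with half the reagent in the second phase, ends at 20.0 min, so late behaviour has to be read from the east run, which is the asked flask itself.

all flasks: substrate 34 mM

| run | reagent in the second phase | temperature | remark | time | volume of the second phase over the first |
|---|---|---|---|---|---|
| east | 1.2 equiv | 60 °C | the very flask that is asked about, followed so far |  |  |
| south-east | 0.60 equiv | 55 °C | run made earlier |  |  |
| flask | 1.20 equiv | 60 °C |  | 5.0 h | 0.25 |

| run | time / min | product / % | substrate / % |
|---|---|---|---|
| east | 25.0 | 13.7 | 85.8 |
| east | 50.0 | 23.8 | 76.4 |
| east | 80.0 | 29.2 | 71.1 |
| east | 150 | 34.4 | 65.5 |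
| east | 300 | 39.3 | 60.2 |
| south-east | 4.00 | 0.4 | 99.6 |
| south-east | 8.00 | 1.5 | 99.1 |
| south-east | 12.0 | 1.6 | 98.1 |
| south-east | 15.0 | 3.0 | 97.3 |
| south-east | 20.0 | 3.8 | 96.0 |

(standard deviation of a reading: 0.3 percentage points)

- in the second phase: reagent in the second phase; everything else is in the first
- charges count per volume of the first phase; a concentration in a rate is the amount of a species over the volume of its own phase; every rate counts per litre of the first phase
- product taken out counts as made
- the numbers in the tables scatter by 0.3 percentage points (one standard deviation)
- on the list of suspects stand: reagent in the reaction phase <-> reagent in the second phase; substrate + reagent in the reaction phase -> product; reagent in the reaction phase <-> dormant form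
- the earlier runs hold the two phases in the same ratio of volumes as the flask asked about
- additions bring no volume worth counting

- blue: change nothing and wait 5.0 h more
- green: at 5.0 h take out 90% of the product then present, then wait 5.0 h
- amber: at 5.0 h raise the temperature by 15 K, then wait 5.0 h
- ochre: at 5.0 h add substrate, 50.0% of the amount charged, then wait 5.0 h

- product, in percent of the substrate first charged, at 5.0 h
- what to do for the largest gain in product; "none" if nothing gains more than 2 percentage points (blue / green / amber / ochre / none)
- product present, with what was taken out counted in, in percent of the substrate first charged, after blue
- product present, with what was taken out counted in, in percent of the substrate first charged, after amber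

"Now" therefore lies close to the east reading of 39.3% at 300 min, and substrate plus product there make 99.5% of the charge, so substrate shows no side exit. But its pseudo-first-order constant sinks from 0.368 h⁻¹ up to the first reading to 0.0338 h⁻¹ between the last two, while the product at 300 min accounts for a third of the reagent charged. So reagent is being held somewhere, and the suspected dormant form offers a place.

The reckoning here freezes the late pace: the tail constant k_t, the logarithm of the ratio of two late substrate readings over the time between them. With k_t held for 5.0 h, blue gives product 49.1%. By the same frozen k_t, ochre gains 17 percentage points on its larger substrate, and amber passes that if 15 K makes k_t twice as large.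

The forecast says 39.3% now, amber as best, 46% after blue, below the reckoning here, and 56% after amber, and it reads the falling pace so: “Active reagent is therefore parked as the dormant form”.

The flask gives 39.8% now, amber as best, 47.8% after blue and 70.4% after amber, so amber stands 14 points above the forecast.

    reagent in the reaction phase ⇌ reagent in the second phase, rate k1*([reagent in the reaction phase] - [reagent in the second phase]/K1) per volume of the first phase (partition coefficient = 2.60, kL = 9.00 × 10⁻⁴ s⁻¹)
    substrate + reagent in the reaction phase → product (k = 0.00810 M⁻¹ s⁻¹, Ea = 78.0 kJ mol⁻¹)
    reagent in the reaction phase ⇌ dormant form (K = 20.0, k = 6.10 × 10⁻⁴ s⁻¹, Ea = 88.0 kJ mol⁻¹, ΔH = −38.0 kJ mol⁻¹)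
    (constants at 60 °C)

The flask is not at rest at 300 min, with substrate at 60.2%. Frozen k_t gave 49.1% after blue against 47.8%. For the neighbour left until 20 h it gives substrate 36.3% against 40.5%, while reagent in the reaction phase goes from 1.03 mM to 0.818 mM. For the flask at ten times the time, k_t gives substrate 13.2% against 22.0%, the dormant form has fallen from 25.6 mM to 13.3 mM, and product has reached 78.0%.

The numbers in the tables were generated by integration for an exercise; scatter was added.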